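**Plan**
1. Retrosynthetic cut 1: the C11'–C12' σ-bond in the middle of the docosyl chain (C1' is the carbon on pyrrole C3). This gives two C12 acids as their N-acyloxyphthalimides: dodecanoic acid and 12-(2-formyl-1H-pyrrol-3-yl)dodecanoic acid.
2. Retrosynthetic cut 2: the pyrrole C3–C1' bond. This gives 3-bromo-1H-pyrrole-2-carbaldehyde and the alkylzinc reagent from methyl 12-bromododecanoate.
3. Forward order: N-Boc protection, Negishi coupling, one-pot carbamate/ester hydrolysis, activation of both acids as redox-active esters, then a nickel-electrocatalytic doubly decarboxylative radical cross-coupling at the cathode that joins C11' to C12' and gives the unprotected target directly.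
4. Enabling feature: C11' and C12' are unfunctionalised primary CH2 carbons of an unbranched chain, so each is the primary radical left when a fatty acid loses CO2. The only ring, the 2-formyl-1H-pyrrole (N1–C2–CHO, a vinylogous formamide), is oxidation-prone but hard to reduce, so the coupling is run reductively at the cathode and not as an anodic Kolbe reaction.
5. The pyrrole ring is bought intact and no ring is formed. The target has no stereocentre, so no stereocontrol is needed.

Key step: step 6

Remark: the target is achiral, so "single enantiomer" carries no stereochemical demand. 3-Bromo-1H-pyrrole-2-carbaldehyde, methyl 12-bromododecanoate and dodecanoic acid are taken as catalogue compounds. Transient radicals and catalyst-bound species are not counted as compounds.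

**Route**

Step 1
Reactants: 1 3-bromo-1H-pyrrole-2-carbaldehyde
Product: 2 tert-butyl 3-bromo-2-formyl-1H-pyrrole-1-carboxylate
Conditions: Boc2O (1.2 equiv), DMAP (10 mol%), MeCN, rt
Reagents that add atoms: di-tert-butyl dicarbonate, CC(C)(C)OC(=O)OC(=O)OC(C)(C)C
Why: DMAP-catalysed N-acylation (Boc protection) of the acidic pyrrole N–H removes the proton that would quench the organozinc reagent of step 2 and makes the C3–Br bond more electron-poor for oxidative addition.

Step 2
Reactants: 2 tert-butyl 3-bromo-2-formyl-1H-pyrrole-1-carboxylate; 3 methyl 12-bromododecanoate
Product: 5 tert-butyl 2-formyl-3-(12-methoxy-12-oxododecyl)-1H-pyrrole-1-carboxylate, via (12-methoxy-12-oxododecyl)zinc bromide 4 (not isolated)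
Conditions: 3, Zn dust (TMSCl/1,2-dibromoethane activation), LiCl, THF, 50 °C; then 2, Pd(OAc)2 (2 mol%), SPhos (4 mol%), THF, rt to 40 °C
Reagents that add atoms: zinc, [Zn] (held only in intermediate 4; none of it remains in 5)
Why: LiCl-promoted zinc insertion into the primary alkyl bromide gives an ester-tolerant alkylzinc halide that should undergo Pd/SPhos Negishi sp2–sp3 coupling at the electron-poor C3–Br bond, since alkylzinc halides do not add to formyl, ester or carbamate groups and the bulky biarylphosphine favours reductive elimination over β-hydride elimination.

Step 3
Reactants: 5 tert-butyl 2-formyl-3-(12-methoxy-12-oxododecyl)-1H-pyrrole-1-carboxylate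
Product: 7 12-(2-formyl-1H-pyrrol-3-yl)dodecanoic acid, via methyl 12-(2-formyl-1H-pyrrol-3-yl)dodecanoate 6 (not isolated)
Conditions: LiOH·H2O (4 equiv), THF/H2O 3:1, rt; then 1 M HCl to pH 3
Reagents that add atoms: lithium hydroxide, [Li+].[OH-]
Why: Hydroxide should first cleave the activated N-acylpyrrole-type carbamate (the 2-formylpyrrolide is a good leaving group) and then saponify the methyl ester, while the non-enolisable vinylogous-formamide aldehyde is expected to survive.

Step 4
Reactants: 7 12-(2-formyl-1H-pyrrol-3-yl)dodecanoic acid
Product: 8 1,3-dioxoisoindolin-2-yl 12-(2-formyl-1H-pyrrol-3-yl)dodecanoate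
Conditions: N-hydroxyphthalimide (1.05 equiv), DIC (1.1 equiv), DMAP (5 mol%), CH2Cl2/THF, 0 °C to rt
Reagents that add atoms: N-hydroxyphthalimide, O=C1c2ccccc2C(=O)N1O
Why: Carbodiimide (Steglich-type) esterification with N-hydroxyphthalimide should give the redox-active ester, because the weakly nucleophilic pyrrole N–H and the aldehyde do not compete with the N-hydroxy nucleophile for the O-acylisourea.

Step 5
Reactants: 9 dodecanoic acid (lauric acid)
Product: 10 1,3-dioxoisoindolin-2-yl dodecanoate
Conditions: N-hydroxyphthalimide (1.0 equiv), DIC (1.1 equiv), DMAP (5 mol%), CH2Cl2, rt
Reagents that add atoms: N-hydroxyphthalimide, O=C1c2ccccc2C(=O)N1O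
Why: The same carbodiimide esterification converts the plain fatty acid into its crystalline redox-active N-acyloxyphthalimide.

Step 6
Reactants: 8 1,3-dioxoisoindolin-2-yl 12-(2-formyl-1H-pyrrol-3-yl)dodecanoate; 10 1,3-dioxoisoindolin-2-yl dodecanoate (3 equiv)
Product: 11 3-docosyl-1H-pyrrole-2-carbaldehyde
Conditions: NiCl2·6H2O (20 mol%), 2,2':6',2''-terpyridine (20 mol%), AgNO3 (0.3 equiv), NMP, Mg anode/RVC cathode, undivided cell, constant current, rt; then 1 M HCl work-up
Reagents that add atoms: none
Why: At the silver-coated cathode, with nickel mediation, each N-acyloxyphthalimide accepts one electron and fragments to phthalimide anion, CO2 and a primary alkyl radical (undecyl from 10, the 11-(2-formyl-1H-pyrrol-3-yl)undecyl radical from 8), while the magnesium anode is consumed as the electron source; a terpyridine-ligated nickel centre captures the two radicals in turn and reductive elimination from the dialkylnickel species forms the C11'–C12' bond. The closest known reaction type is the nickel-electrocatalytic doubly decarboxylative C(sp3)–C(sp3) cross-coupling of two redox-active esters, the reductive counterpart of a mixed Kolbe electrolysis, which is established for primary–primary pairs. No ring is closed and no stereocentre is created. The step needs cross- over homo-selectivity and chemoselectivity for the active esters over the formyl group and the pyrrole; the first is addressed by using the cheap lauric ester 10 in threefold excess, so that the radical from 8 should meet mostly undecyl partners and the main by-product, docosane, is non-polar and should wash off silica with hexane ahead of the polar product. The second is secured by the substrate itself, since the N1–C2–CHO vinylogous formamide is much harder to reduce than an N-acyloxyphthalimide, its N–H is too weakly acidic to be deprotonated by phthalimide anion, and working at the cathode avoids the anodic oxidation that a pyrrole would suffer in a classical Kolbe coupling. The eleven-carbon tether keeps the radical centre remote from the ring, so no cyclisation onto the pyrrole should compete.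

**Compound list**
1 | 3-bromo-1H-pyrrole-2-carbaldehyde | O=Cc1[nH]ccc1Br | starting material
2 | tert-butyl 3-bromo-2-formyl-1H-pyrrole-1-carboxylate | CC(C)(C)OC(=O)n1ccc(Br)c1C=O | intermediate
3 | methyl 12-bromododecanoate | COC(=O)CCCCCCCCCCCBr | starting material
4 | (12-methoxy-12-oxododecyl)zinc bromide | COC(=O)CCCCCCCCCCC[Zn]Br | intermediate (not isolated)
5 | tert-butyl 2-formyl-3-(12-methoxy-12-oxododecyl)-1H-pyrrole-1-carboxylate | COC(=O)CCCCCCCCCCCc1ccn(C(=O)OC(C)(C)C)c1C=O | intermediate
6 | methyl 12-(2-formyl-1H-pyrrol-3-yl)dodecanoate | COC(=O)CCCCCCCCCCCc1cc[nH]c1C=O | intermediate (not isolated)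
7 | 12-(2-formyl-1H-pyrrol-3-yl)dodecanoic acid | OC(=O)CCCCCCCCCCCc1cc[nH]c1C=O | intermediate
8 | 1,3-dioxoisoindolin-2-yl 12-(2-formyl-1H-pyrrol-3-yl)dodecanoate | O=C1c2ccccc2C(=O)N1OC(=O)CCCCCCCCCCCc1cc[nH]c1C=O | intermediate
9 | dodecanoic acid (lauric acid) | CCCCCCCCCCCC(=O)O | starting material
10 | 1,3-dioxoisoindolin-2-yl dodecanoate | CCCCCCCCCCCC(=O)ON1C(=O)c2ccccc2C1=O | intermediate
11 | 3-docosyl-1H-pyrrole-2-carbaldehyde | CCCCCCCCCCCCCCCCCCCCCCc1cc[nH]c1C=O | target

**Summary**
Total step count: 6. Longest linear sequence: 5 steps (steps 1, 2, 3, 4 and 6); step 5 prepares the second coupling partner in one step from dodecanoic acid.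

**The three steps most likely to fail, each with its fallback**

First, step 6. Statistical homocoupling, hydrogen-atom quench or disproportionation of the two primary radicals may outrun the nickel-mediated cross-coupling. The formyl group may also be engaged by low-valent nickel or reduced at the cathode, and chain-shortened by-products of similar polarity would then burden the purification. The fallback sets out from compound 2 and comes back to the route at compound 11. Commercial 1-bromodocosane, treated with activated zinc dust and LiCl in THF at 50 °C, would give docosylzinc bromide F1 as a THF solution. Coupling of this reagent with 2 under the Pd(OAc)2/SPhos Negishi conditions of step 2 would give tert-butyl 3-docosyl-2-formyl-1H-pyrrole-1-carboxylate F2 as the protected target. K2CO3 in MeOH/THF at rt would then remove the Boc group by methanolysis to give 11. In this fallback the whole C22 chain is introduced at pyrrole C3 by a two-electron sp2–sp3 coupling, and no radical or electrochemical step is involved.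

Second, step 2. Zinc insertion may be slow or incomplete, the alkylzinc may be protonated, β-hydride elimination may follow transmetalation, or the bromopyrrole may be protodebrominated. The fallback sets out from compounds 2 and 3 and comes back at compound 5. It is a nickel-catalysed reductive cross-electrophile coupling of the aryl bromide with the alkyl bromide (NiI2, 4,4'-di-tert-butyl-2,2'-bipyridine, NaI, Zn powder, DMA, 60 °C). No organometallic reagent is preformed and the alkyl partner enters as a radical captured by an aryl-nickel species. No new compound arises on the way.

Third, step 3. Cannizzaro-type disproportionation or base-induced degradation of the formylpyrrole may occur under hydroxide, and the long-chain carboxylate soap may form emulsions on work-up. The fallback sets out from compound 5 and comes back at compound 7. It unmasks the two groups separately without base. TFA in CH2Cl2 at 0 °C would remove the Boc group to give compound 6, now isolated. Immobilised Candida antarctica lipase B in pH 7 phosphate buffer with MTBE as co-solvent at 35 °C would then hydrolyse the fatty methyl ester to 7 under neutral conditions.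

**Further compounds**
F1 | step 6 | docosylzinc bromide | CCCCCCCCCCCCCCCCCCCCCC[Zn]Br
F2 | step 6 | tert-butyl 3-docosyl-2-formyl-1H-pyrrole-1-carboxylate | CCCCCCCCCCCCCCCCCCCCCCc1ccn(C(=O)OC(C)(C)C)c1C=O
F0 | step 2 | none | none
F0 | step 3 | none | none
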